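**Remark on naming.** Ar = 2,4,5-trimethoxyphenyl. Ring compounds are named with the locants C1–C11 fixed in the analysis below, and CIP descriptors are quoted for these locants. The SMILES in the compound list are authoritative.

## Analysis of the target

Tatanan B (20) is a spiro[5.5]undecane in which a fully substituted cyclohexane, ring A, shares one carbon with a 2,5-dimethoxycyclohexa-2,5-dienone, ring B. Ring A is numbered C1 (ethyl), C2 (methyl), C3 (Ar), C4 (methyl), C5 (Ar) and C6 (spiro carbon); ring B continues with C7 (CH), C8 (methoxy), C9 (carbonyl), C10 (CH) and C11 (methoxy). All six carbons of ring A are contiguous stereocentres, (1R,2S,3S,4R,5R,6S). The ethyl group, the C2 methyl group and both aryl groups lie on one face and the C4 methyl group on the other, so in the chair everything is equatorial except the C2 methyl group, which is axial; at C6 the CH carbon C7 is axial, on the side of that methyl group, and the methoxy-bearing C11 is equatorial. The sensitive parts are the cross-conjugated dienone with its vinylogous ester (hydrolysis, nucleophiles, acid-induced rearrangement) and the two very electron-rich arenes (oxidants, electrophiles). The difficulty is that ring A has no heteroatom handle, that five methine centres must be set with no later chance to correct the axial methyl group, and that the quaternary carbon C6 sits between two of them. The strategy rests on two features: C3 (Ar) and C4 (methyl) are trans exactly as in the commercial E-propenylarene α-asarone (8), and C6 can be traced back to the oxygen-bearing inner carbon of a diene C5=C6–C1=C2 whose ends carry the C5 aryl group and the C2 methyl group.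

## Retrosynthetic reasoning

**Ring B (20 to 14 and 17).** The dienone is the most fragile part of 20, so it is removed first and therefore made last. Cutting C6–C11 and C7–C8 gives aldehyde 14, in which C7 is the formyl carbon, and the four-carbon enone 17, which already holds C8–C11 with both methoxy groups and the carbonyl in place. This cut is preferred to one through a ring B dione because the position of the vinylogous ester is then written into the reagent and is not left to a regioselective O-methylation. The forward step has to create the quaternary carbon C6 by conjugate addition–elimination at C11, on the face away from the axial C2 methyl group, and then close C7–C8 by aldol condensation.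

**One-carbon homologation (14 to 10).** Removing the formyl carbon (C6–C7) leads back to ketone 10 through alcohol 13 and the exocyclic alkene 11. Methylenation, hydroboration and oxidation are chosen over a basic one-carbon olefination because C1 and C5 are epimerisable as long as C6 is a carbonyl carbon. The configuration at C6 in 13 and 14 does not matter, since C6 is planar again in the enolate.

**C1 (10 to 9).** Ketone 10 is the desilylated form of silyl enol ether 9. The only bond made is C1–H, and the forward protonation must deliver hydrogen to C1 anti to the neighbouring methyl group so that the ethyl group becomes equatorial.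

**Ring A (9 to 7 and 8).** The double bond C1=C6 of 9 marks a cyclohexene. Cutting C4–C5 and C2–C3 divides ring A into the two-carbon unit 8 (C3, C4) and the four-carbon siloxydiene 7 (C5, C6, C1, C2). No other pair of bonds takes the trans C3/C4 relationship from a commercial alkene and at the same time turns the future spiro carbon into a functionalised carbon. Both partners are electron-rich, so a thermal cycloaddition is not available and the union has to run through a radical cation. The step must form two bonds, one ring and four stereocentres with control of regiochemistry, of the endo placement of the C3 aryl group and of the absolute sense.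

**Diene (7 to 1 and 3).** Diene 7 is the Z silyl enol ether of enone 6. The C5–C6 bond of 6 is cut between the benzylic carbon and the carbonyl carbon, which leads through alcohol 5 to the Grignard reagent 4, made from chloride 2 and hence from alcohol 1, and to enal 3, which supplies the E trisubstituted double bond C1=C2 ready-made.

**Enone reagent (17 to 15 and 16).** Enone 17 is cut between its carbonyl carbon and the vinylic carbon, giving acid chloride 15 and ketene acetal 16, both commercial.

## Alternatives that were turned down

**Alternative 1:** anodic ipso-spirocyclisation.
- Disconnection: C1–C6, with ring B traced back to a third trimethoxyphenyl group whose ipso carbon is C6. The open-chain precursor A2 carries two identical aryl groups on C5 and an allylsilane ending at C1.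
- Forward key step: anodic oxidation turns one arene into its radical cation, the allylsilane carbon C1 attacks its ipso carbon, and a second electron with loss of the para O-methyl group gives the vinyl spirodienone A1. Selective hydrogenation of the vinyl group would then give 20.
- For: ring B arrives with the correct oxygenation in one step from an ordinary arene. On this point the alternative is stronger than the chosen route, which spends five operations on ring B and has to form the quaternary carbon intermolecularly.
- Against: A2 needs the C2–C4 stereotriad built in an open chain, which is a separate asymmetric synthesis. The cyclisation must choose between two constitutionally identical, diastereotopic aryl groups (this sets C5) and between two faces (this sets C6), and set C1 as well, with little in the transition state to tell the options apart. Three equally oxidisable arenes, ortho instead of ipso attack and over-oxidation add to the risk.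
- Comparison: the chosen route takes four stereocentres from alkene geometry in one intermolecular step between two simple π-components. Its price is the late construction of ring B.

**Alternative 2:** donor–acceptor cyclobutane opened by 8.
- Disconnection: C3–C4 and C5–C6. Ring A comes from the four-carbon cyclobutane diester A4 (C6 as malonate carbon, C1, C2 and the aryl-bearing C3) and the two-carbon alkene 8.
- Forward key step: a Lewis acid opens the C3–C6 bond to a benzylic cation and a malonate anion, C4 of 8 attacks C3, and the new cation at C5 is captured by the malonate to give A3.
- For: it uses 8 in the same role as the chosen route. C1 and C2 enter already fixed, so there is no epimerisable C1, and C6 is quaternary from the start. On these two points it is stronger.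
- Against: C3 is planar in the intermediate, so C3, C4 and C5 are set in a stepwise cationic sequence with no geometric memory, and the required arrangement (C3 aryl cis to an axial C2 methyl group) is not the obviously preferred one. Free cations next to trimethoxyarenes invite Friedel–Crafts closure. A4 needs its own enantioselective synthesis with cis ethyl and methyl groups. Turning the two diastereotopic esters of A3 into ring B means differentiating them, which decides C6 and costs more steps than the homologation used here.
- Comparison: the chosen route offers one-step stereocontrol from alkene geometries and a much shorter path to both partners, at the cost of setting C1 and C6 afterwards.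

**Alternative 3:** phenol para-carbon as double Michael donor.
- Disconnection: C5–C6 and C1–C6. Ring A comes from the cross-conjugated dienone A6 (C1–C5) and the para carbon of phenol A7, which becomes C6.
- Forward key step: a chiral primary ammonium salt activates A6 as an iminium ion for conjugate addition of the para carbon to one enone terminus; under base the phenolate attacks the second terminus through the same carbon and dearomatises, giving spirodienone A5.
- For: ring B comes from a commercial phenol with no separate construction, the first bond is formed under a well-understood kind of asymmetric catalysis, and the spirocycle is reached in very few steps. On enantiocontrol and on ring B it is stronger than the chosen route.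
- Against: A5 has a ketone at C3 and the wrong configuration at C2. The aryl group must be added at C3 and the oxygen removed stereoselectively while the dienone of ring B competes as an electrophile, and C2 must be inverted to the axial position against thermodynamics. α-Branched enones are sluggish iminium substrates, and O- instead of para-C-alkylation is a further risk.
- Comparison: the chosen route places both aryl groups and both methyl groups in their final configuration in the key step and never carries the dienone through later steps.

Key step: step 5

**Assumption:** which antipode of the chiral anion leads to the (2R,3R,4R,5R) series of 9 cannot be foretold. The one that does would be identified in the first runs, and the route is written for it.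

**Remark on the catalyst:** Ru(bpz)3(X)2 (bpz = 2,2′-bipyrazine; X− = confined imidodiphosphorimidate anion built from two 3,3′-diaryl-BINOL units with N-triflyl groups) is prepared beforehand by anion exchange from Ru(bpz)3(PF6)2 and is not counted as a step.

## Route

Step 1
Reactants: 1 2,4,5-trimethoxybenzyl alcohol
Product: 2 2,4,5-trimethoxybenzyl chloride
Conditions: SOCl2, CH2Cl2, 0 °C
Reagents that add atoms: thionyl chloride, O=S(Cl)Cl
Why: Chlorodehydroxylation through the chlorosulfite; the donor-activated benzylic carbon ionises readily, so the exchange is fast at 0 °C, and the crude chloride is used at once because it solvolyses easily.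

Step 2
Reactants: 2 2,4,5-trimethoxybenzyl chloride; 3 (E)-2-ethylbut-2-enal
Product: 5 (E)-3-ethyl-1-(2,4,5-trimethoxyphenyl)pent-3-en-2-ol (racemic), via Grignard reagent 4 (not isolated)
Conditions: Mg, THF, 0 °C (slow addition, high dilution); then 3, −78 → 0 °C; aq NH4Cl
Reagents that add atoms: none
Why: Magnesium insertion at high dilution keeps Wurtz coupling down, and the Grignard addition to the α-branched enal goes to the carbonyl carbon (1,2-addition); the carbinol centre forms as a racemate and is removed in step 3.

Step 3
Reactants: 5 (E)-3-ethyl-1-(2,4,5-trimethoxyphenyl)pent-3-en-2-ol
Product: 6 (E)-3-ethyl-1-(2,4,5-trimethoxyphenyl)pent-3-en-2-one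
Conditions: Dess–Martin periodinane, CH2Cl2, 0 °C → rt
Reagents that add atoms: none
Why: Dess–Martin oxidation of a secondary allylic alcohol under neutral, non-enolising conditions, which leaves the E double bond and the acidic benzylic methylene of the product untouched.

Step 4
Reactants: 6 (E)-3-ethyl-1-(2,4,5-trimethoxyphenyl)pent-3-en-2-one
Product: 7 (1Z,3E)-3-ethyl-2-(triisopropylsiloxy)-1-(2,4,5-trimethoxyphenyl)penta-1,3-diene
Conditions: TIPSOTf, Et3N, CH2Cl2, 0 °C → rt
Reagents that add atoms: triisopropylsilyl trifluoromethanesulfonate, CC(C)[Si](OS(=O)(=O)C(F)(F)F)(C(C)C)C(C)C
Why: Soft enolisation: the silyl triflate activates the carbonyl and the amine removes the more acidic benzylic α-hydrogen, giving the conjugated silyl enol ether with aryl cis to oxygen (1Z), since the other isomer would press the aryl group against the branched alkenyl substituent; the 3E bond is not involved. The bulky triisopropylsilyl group is chosen to survive chromatography and the oxidising conditions of step 5.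

Step 5
Reactants: 7 (1Z,3E)-3-ethyl-2-(triisopropylsiloxy)-1-(2,4,5-trimethoxyphenyl)penta-1,3-diene; 8 α-asarone
Product: 9 ring A silyl enol ether, (2R,3R,4R,5R)-1-ethyl-2,4-dimethyl-6-(triisopropylsiloxy)-3,5-bis(2,4,5-trimethoxyphenyl)cyclohex-1(6)-ene
Conditions: 8 (2 equiv), Ru(bpz)3(X)2 (2 mol %, X− of the appropriate handedness), blue LEDs, air, CH2Cl2, −30 °C
Reagents that add atoms: none
Why: Proposed new method: the excited divalent ruthenium complex removes one electron from 8 (or from the equally electron-rich 7, with the same outcome), and in the weakly polar medium the radical cation is held in a contact ion pair by the confined chiral anion X−, which is expected to bias the face on which the first bond forms; the closest known reaction types are the racemic visible-light radical-cation Diels–Alder reaction of anethole-type styrenes with dienes under Ru(bpz)3 salts and chiral-anion-paired photoredox cycloadditions of such styrenes. The enol-ether carbon C5 of 7, its most nucleophilic position, bonds to the β-carbon C4 of the styrene radical cation, which leaves a benzylic radical at C3 and a 2-siloxyallyl cation spanning C6–C1–C2. Ring A then closes by six-membered union of C3 with the allyl terminus C2 (6-endo with respect to the allyl unit) and not by four-membered closure at C6, and any vinylcyclobutane that forms reopens under the oxidising conditions; the product radical cation oxidises a further molecule of 8 and carries the chain. C3/C4 trans is inherited from the E geometry of 8, C2/C5 cis from the two outward substituents (methyl and aryl) on the termini of the s-cis diene, and the C3 aryl group ends cis to both through an aryl-endo arrangement, which is also the low-energy closure with C3, C4 and C5 all equatorial. The absolute sense rests on the ion pair alone. The step needs C4–C5 to form before C2–C3, which the matched polarity secures (C5 is the enol-ether β-carbon, C4 the electrophilic terminus of the radical cation), and it needs cross- over homo-coupling, which is favoured because [2+2] dimers of 8 form reversibly. The triisopropylsilyl group protects the oxidised enol ether from desilylation.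

Step 6
Reactants: 9 ring A silyl enol ether
Product: 10 (1R,2R,3S,4R,5R)-1-ethyl-2,4-dimethyl-3,5-bis(2,4,5-trimethoxyphenyl)cyclohexan-6-one
Conditions: TBAF, AcOH, THF, −78 → −20 °C
Reagents that add atoms: none
Why: Fluoride cleaves the Si–O bond and the enol(ate) is protonated at C1 under kinetic control, axially and anti to the pseudoaxial C2 methyl group, which places the ethyl group equatorial and cis to that methyl (1R). Buffering with acetic acid prevents base-mediated equilibration, on which the route does not rely because the equatorial preference of an ethyl group next to an axial methyl group is small; C5 stays as set.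

Step 7
Reactants: 10 ring A ketone
Product: 11 (1R,2S,3S,4R,5S)-1-ethyl-2,4-dimethyl-6-methylidene-3,5-bis(2,4,5-trimethoxyphenyl)cyclohexane
Conditions: Cp2TiMe2, toluene/THF, 70 °C, dark
Reagents that add atoms: dimethyltitanocene, C[Ti+2]C.c1cc[cH-]c1.c1cc[cH-]c1
Why: Petasis methylenation: thermolysis gives the titanium methylidene, which converts C=O into C=CH2 through an oxatitanacyclobutane. The reagent is not basic, so the α-centres C1 and C5 are not enolised, and it is small enough for a ketone flanked by two substituents.

Step 8
Reactants: 11 C6-methylidene compound
Product: 13 C6-hydroxymethyl compound (C6 epimers), via alkylborane 12 (not isolated)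
Conditions: BH3·THF, THF, 0 °C → rt; then NaOH, H2O2, 0 °C → rt
Reagents that add atoms: hydrogen peroxide, OO
Why: Hydroboration places boron on the unhindered methylene carbon (anti-Markovnikov, four-centre syn addition) and oxidation replaces boron by hydroxyl with retention. The new centre C6 may form as a mixture, which is of no consequence because C6 becomes trigonal again in step 11.

Step 9
Reactants: 13 C6-hydroxymethyl compound
Product: 14 (1R,2S,3S,4R,5S)-1-ethyl-2,4-dimethyl-3,5-bis(2,4,5-trimethoxyphenyl)cyclohexane-6-carbaldehyde (C6 epimers)
Conditions: Dess–Martin periodinane, CH2Cl2, 0 °C → rt
Reagents that add atoms: none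
Why: Dess–Martin oxidation stops at the aldehyde and is mild enough for the electron-rich arenes; both C6 epimers give the same enolate in step 11.

Step 10
Reactants: 15 methoxyacetyl chloride; 16 1,1-dimethoxyethene
Product: 17 1,4,4-trimethoxybut-3-en-2-one
Conditions: pyridine, CH2Cl2, −10 °C → rt
Reagents that add atoms: none
Why: C-Acylation of a ketene acetal at its nucleophilic carbon by the acyl chloride, followed by loss of a proton from the dialkoxycarbenium intermediate to pyridine before chloride can dealkylate it. This is the standard acylation of enol ethers and ketene acetals and gives the β,β-dimethoxy enone.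

Step 11
Reactants: 14 ring A aldehyde; 17 1,4,4-trimethoxybut-3-en-2-one
Product: 20 tatanan B, via keto aldehyde 18 (not isolated), via aldol 19 (not isolated)
Conditions: KH, THF, 0 °C; then 17, 18-crown-6, 0 → 45 °C
Reagents that add atoms: none
Why: Robinson-type spiroannulation in which the Michael step is a conjugate addition–elimination: the potassium enolate of 14 attacks the ketene-acetal carbon of 17 (C6–C11) with loss of methoxide, and the liberated methoxide drives the aldol condensation of the C8 methylene onto the now non-enolisable aldehyde C7 and the dehydration to the dienone. The acceptor approaches C6 on the face opposite the axial C2 methyl group (equatorial attack), so C11 ends equatorial and C7 axial, which is the 6S configuration. The position of the vinylogous ester is fixed by the reagent.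

## Compound list

1 | 2,4,5-trimethoxybenzyl alcohol | COc1cc(OC)c(CO)cc1OC | starting material
2 | 2,4,5-trimethoxybenzyl chloride | COc1cc(OC)c(CCl)cc1OC | intermediate
3 | (E)-2-ethylbut-2-enal | C/C=C(CC)/C=O | starting material
4 | (2,4,5-trimethoxybenzyl)magnesium chloride | COc1cc(OC)c(C[Mg]Cl)cc1OC | intermediate
5 | (E)-3-ethyl-1-(2,4,5-trimethoxyphenyl)pent-3-en-2-ol, racemic at the carbinol carbon | C/C=C(CC)/C(O)Cc1cc(OC)c(OC)cc1OC | intermediate
6 | (E)-3-ethyl-1-(2,4,5-trimethoxyphenyl)pent-3-en-2-one | C/C=C(CC)/C(=O)Cc1cc(OC)c(OC)cc1OC | intermediate
7 | (1Z,3E)-3-ethyl-2-(triisopropylsiloxy)-1-(2,4,5-trimethoxyphenyl)penta-1,3-diene | C/C=C(CC)/C(O[Si](C(C)C)(C(C)C)C(C)C)=C/c1cc(OC)c(OC)cc1OC | intermediate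
8 | α-asarone, (E)-1,2,4-trimethoxy-5-(prop-1-enyl)benzene | COc1cc(OC)c(/C=C/C)cc1OC | starting material
9 | ring A silyl enol ether, (2R,3R,4R,5R), C1=C6 double bond, triisopropylsiloxy on C6 | CCC1=C(O[Si](C(C)C)(C(C)C)C(C)C)[C@@H](c2cc(OC)c(OC)cc2OC)[C@H](C)[C@@H](c2cc(OC)c(OC)cc2OC)[C@H]1C | intermediate
10 | ring A ketone, (1R,2R,3S,4R,5R), C6 = carbonyl; systematic name (2R,3R,4S,5R,6R)-2-ethyl-3,5-dimethyl-4,6-bis(2,4,5-trimethoxyphenyl)cyclohexan-1-one | CC[C@@H]1[C@H](C)[C@H](c2cc(OC)c(OC)cc2OC)[C@@H](C)[C@H](c2cc(OC)c(OC)cc2OC)C1=O | intermediate
11 | C6-methylidene compound, (1R,2S,3S,4R,5S) | CC[C@@H]1[C@H](C)[C@H](c2cc(OC)c(OC)cc2OC)[C@@H](C)[C@H](c2cc(OC)c(OC)cc2OC)C1=C | intermediate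
12 | C6-(boranylmethyl) compound, (1R,2S,3S,4R,5S), C6 epimers | CC[C@@H]1[C@H](C)[C@H](c2cc(OC)c(OC)cc2OC)[C@@H](C)[C@H](c2cc(OC)c(OC)cc2OC)C1CB | intermediate
13 | C6-hydroxymethyl compound, (1R,2S,3S,4R,5S), C6 epimers | CC[C@@H]1[C@H](C)[C@H](c2cc(OC)c(OC)cc2OC)[C@@H](C)[C@H](c2cc(OC)c(OC)cc2OC)C1CO | intermediate
14 | C6-carbaldehyde, (1R,2S,3S,4R,5S), C6 epimers | CC[C@@H]1[C@H](C)[C@H](c2cc(OC)c(OC)cc2OC)[C@@H](C)[C@H](c2cc(OC)c(OC)cc2OC)C1C=O | intermediate
15 | methoxyacetyl chloride | COCC(=O)Cl | starting material
16 | 1,1-dimethoxyethene | C=C(OC)OC | starting material
17 | 1,4,4-trimethoxybut-3-en-2-one | COCC(=O)C=C(OC)OC | intermediate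
18 | keto aldehyde, (1R,2S,3S,4R,5R,6R): C6 carries the formyl group (C7) and the (E)-1,4-dimethoxy-3-oxobut-1-enyl chain (C11–C8); the enol-ether geometry equilibrates | CC[C@@H]1[C@H](C)[C@H](c2cc(OC)c(OC)cc2OC)[C@@H](C)[C@H](c2cc(OC)c(OC)cc2OC)[C@@]1(C=O)/C(OC)=C\C(=O)COC | intermediate
19 | aldol, ring B closed with hydroxyl on C7 and methoxy on C8 (mixture at C7 and C8), ring A and C6 as in 20 | CC[C@@H]1[C@H](C)[C@H](c2cc(OC)c(OC)cc2OC)[C@@H](C)[C@H](c2cc(OC)c(OC)cc2OC)[C@]12C(O)C(OC)C(=O)C=C2OC | intermediate
20 | tatanan B, (1R,2S,3S,4R,5R,6S) | CC[C@@H]1[C@H](C)[C@H](c2cc(OC)c(OC)cc2OC)[C@@H](C)[C@H](c2cc(OC)c(OC)cc2OC)[C@]12C=C(OC)C(=O)C=C2OC | target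

## Step count and least certain steps

Total: 11 steps. Longest linear sequence: 10 steps (steps 1–9 and 11, from 1 to 20); step 10 is a one-step side branch to reagent 17.

**Step 5 (key step, the one step beyond known chemistry).** The ion pair may be too loose to transmit chirality, or the hole may be passed on through solvent-separated pairs, so that enantioselectivity is low. Other possible failures are regiochemical leakage (first bond at C2 instead of C5), slow turnover while 8 cycles through its reversible [2+2] dimer, desilylation of the oxidised enol ether, and consumption of 7 by singlet oxygen. The fallback uses known chemistry only. It sets out from 7 and 8 with the achiral salt Ru(bpz)3(PF6)2 under visible light and air, the established racemic radical-cation Diels–Alder reaction, which would give 9 together with its enantiomer F1. Desilylation under the conditions of step 6 would give the racemic ketone, that is 10 beside its enantiomer F2. Preparative chromatography on a chiral stationary phase (amylose tris(3,5-dimethylphenylcarbamate)) would deliver 10, where the route is rejoined.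

**Step 11.** The hindered enolate may fail to attack the weakly electrophilic ketene-acetal carbon (proton transfer to 17, bonding through oxygen, or self-condensation of 17 instead). The hydroxide set free may hydrolyse the vinylogous ester, or the facial bias at C6 may be insufficient. The fallback changes the nucleophile and the mode of activation. It sets out from 14, which is converted with TMSOTf and Et3N into the trimethylsilyl enol ether of 14 F3. A Mukaiyama-type conjugate addition–elimination with 17 under catalytic TMSOTf at −78 °C, in which silicon is passed to the departing methoxy group, would give keto aldehyde 18, now isolated. K2CO3 in methanol would then close ring B to 20. The route is rejoined at 18.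

**Step 6.** Protonation at C1 may show incomplete facial selectivity, or C1 may epimerise later, because the thermodynamic preference for the equatorial ethyl group is small. The fallback gives up kinetic control for equilibrium control with recycling. It sets out from the mixture of 10 and the C1 epimer of 10 F4; the two are separated by chromatography or crystallisation, the unwanted epimer is re-equilibrated with DBU in toluene and separated again. The route is rejoined at 10.

**Step 2.** Wurtz homocoupling may compete during magnesium insertion into the very reactive chloride, and the benzylic Grignard reagent may attack through its ring ortho position. The fallback replaces addition and oxidation by an acylation. It sets out from 2 and 3. Zinc dust with LiCl in THF would convert 2 into (2,4,5-trimethoxybenzyl)zinc chloride F5, an insertion that does not suffer from homocoupling. Pinnick oxidation of 3 (NaClO2, NaH2PO4, 2-methylbut-2-ene) would give (E)-2-ethylbut-2-enoic acid F6, and oxalyl chloride with catalytic DMF would give (E)-2-ethylbut-2-enoyl chloride F7. Negishi acylation of F5 with F7 under the zerovalent palladium complex Pd(PPh3)4 would give 6 directly, where the route is rejoined.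

## Further compounds

F1 | step 5 | enantiomer of 9, formed beside 9 in the racemic cycloaddition | CCC1=C(O[Si](C(C)C)(C(C)C)C(C)C)[C@H](c2cc(OC)c(OC)cc2OC)[C@@H](C)[C@H](c2cc(OC)c(OC)cc2OC)[C@@H]1C
F2 | step 5 | enantiomer of 10 | CC[C@H]1[C@@H](C)[C@@H](c2cc(OC)c(OC)cc2OC)[C@H](C)[C@@H](c2cc(OC)c(OC)cc2OC)C1=O
F3 | step 11 | trimethylsilyl enol ether of 14 (enol-ether geometry not defined) | CC[C@@H]1[C@H](C)[C@H](c2cc(OC)c(OC)cc2OC)[C@@H](C)[C@H](c2cc(OC)c(OC)cc2OC)C1=CO[Si](C)(C)C
F4 | step 6 | C1 epimer of 10 | CC[C@H]1[C@H](C)[C@H](c2cc(OC)c(OC)cc2OC)[C@@H](C)[C@H](c2cc(OC)c(OC)cc2OC)C1=O
F5 | step 2 | (2,4,5-trimethoxybenzyl)zinc chloride | COc1cc(OC)c(C[Zn]Cl)cc1OC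
F6 | step 2 | (E)-2-ethylbut-2-enoic acid | C/C=C(CC)/C(=O)O
F7 | step 2 | (E)-2-ethylbut-2-enoyl chloride | C/C=C(CC)/C(=O)Cl
A1 | alternative 1 | C1-vinyl spirodienone (20 with vinyl in place of ethyl) | C=C[C@@H]1[C@H](C)[C@H](c2cc(OC)c(OC)cc2OC)[C@@H](C)[C@H](c2cc(OC)c(OC)cc2OC)[C@]12C=C(OC)C(=O)C=C2OC
A2 | alternative 1 | open-chain (E)-allyltrimethylsilane with C2–C4 set and two aryl groups on C5 | C[Si](C)(C)C/C=C/[C@H](C)[C@H](c1cc(OC)c(OC)cc1OC)[C@@H](C)C(c1cc(OC)c(OC)cc1OC)c1cc(OC)c(OC)cc1OC
A3 | alternative 2 | ring A with C1–C5 set and two methyl esters on C6 | CC[C@@H]1[C@H](C)[C@H](c2cc(OC)c(OC)cc2OC)[C@@H](C)[C@H](c2cc(OC)c(OC)cc2OC)C1(C(=O)OC)C(=O)OC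
A4 | alternative 2 | dimethyl 2-ethyl-3-methyl-4-(2,4,5-trimethoxyphenyl)cyclobutane-1,1-dicarboxylate, ethyl and methyl cis, aryl-bearing carbon undefined because it is ionised | CC[C@@H]1[C@H](C)C(c2cc(OC)c(OC)cc2OC)C1(C(=O)OC)C(=O)OC
A5 | alternative 3 | spiro C3 ketone with C1, C5 and C6 as in 20 and C2 methyl equatorial | CC[C@@H]1[C@@H](C)C(=O)[C@@H](C)[C@H](c2cc(OC)c(OC)cc2OC)[C@]12C=C(OC)C(=O)C=C2OC
A6 | alternative 3 | (1E,4E)-2,4-dimethyl-1-(2,4,5-trimethoxyphenyl)hepta-1,4-dien-3-one | O=C(/C(C)=C/c1cc(OC)c(OC)cc1OC)/C(C)=C/CC
A7 | alternative 3 | 2,5-dimethoxyphenol | COc1ccc(OC)c(O)c1
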